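Charge the theta flask as planned and take one reading at 15 min, provided that reading will stand clear of the scatter; the reckoning below tests that condition.

| flask | starting material | coupling partner | catalyst | time |
|---|---|---|---|---|
| gamma | 300 mM | 450 mM | 1.50 mM |  |
| epsilon | 300 mM | 230 mM | 1.50 mM |  |
| alpha | 900 mM | 450 mM | 1.50 mM |  |
| theta | 300 mM | 150 mM | 0.490 mM | 15 min |

| gamma run: time / min | gamma run: [target] / mM | epsilon run: time / min | epsilon run: [target] / mM | alpha run: time / min | alpha run: [target] / mM |
|---|---|---|---|---|---|
| 0.60 | 12.4 | 0.60 | 6.8 | 0.60 | 37.3 |
| 0.95 | 20.6 | 0.95 | 13.9 | 0.95 | 52.3 |
| 1.5 | 28.9 | 1.5 | 16.9 | 1.5 | 72.8 |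
| 2.4 | 36.6 | 2.4 | 23.6 | 2.4 | 94.7 |
| 3.8 | 45.4 | 3.8 | 33.2 | 3.8 | 114.6 |
| 6.0 | 56.2 | 6.0 | 38.1 | 6.0 | 132.5 |
| 9.5 | 57.9 | 9.5 | 42.2 | 9.5 | 146.3 |
| 15 | 63.3 | 15 | 43.9 | 15 | 153.4 |

(readings scatter by 2 mM)

- Overall: starting material + coupling partner -> target, with catalyst as catalyst.
- Constant volume, constant temperature.
- Readings of a species count what is bound in complexes too.
- An order is taken over about fifteen percent of the charge, up and down.

1. the power of [coupling partner] that the first rate follows, about the charge of the gamma run; measure it at two percent of starting material made into target
2. the power of [starting material] that the first rate follows, about the charge of the gamma run; measure it at two percent of starting material made into target (one fixed amount of target, the same in the runs compared)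
3. target in the theta run at 15 min, as a share of the starting material charged

I take as first rate the first reading of target divided by its time, 0.60 min: 20.7 mM/min in the gamma run, 11.3 mM/min in the epsilon run and 62.2 mM/min in the alpha run. Going from 450 mM to 230 mM of coupling partner multiplies it by 0.546, so I reckon an order of 0.895. Going from 300 mM to 900 mM of starting material multiplies it by 3.00, so I reckon 1.00. Both steps are wider than the one asked and rest on single scattered readings, so both orders are rough.

I carry one quantity, the working time. For the gamma run, the working time, its target at 15 min divided by its first rate, is 3.06 min. The epsilon run, with less coupling partner, gives a longer 3.87 min.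

The theta flask has the gamma run's starting material. I scale the gamma run's first rate by catalyst to the first power, which these runs do not test, and by coupling partner to my order, giving 2.53 mM/min. Extending the working-time trend as a power of the coupling partner charge down to 150 mM gives 4.50 min. So I expect 11.4 mM, or 3.79% of the starting material, far less than the 150 mM that the coupling partner, the limiting reagent, allows. That is 5.68 standard deviations, so I leave the charge unchanged and take the one reading.

The forecast gives 0.8, 1.05 and 4%, and its ground is that “the rate falls on a common clock”.

The flask gives 0.77, 1.1 and 4.42%.

    catalyst + starting material ⇌ catalyst-substrate complex (217.2 /M/min, 744.0 /min)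
    catalyst-substrate complex + coupling partner → target + catalyst (672.0 /M/min)
    starting material → decomposed substrate (0.1470 /min)
    2 coupling partner → lost reagent (0.5262 /M/min)

In the theta flask, 13.3 mM of target over my first rate makes a working time of 5.25 min, longer than my 4.50 min; target formed while starting material decayed to decomposed substrate with a lifetime of 6.80 min and coupling partner paired off to lost reagent with a first half-life by this step alone of 6.33 min. In the alpha run, the working time read from the simulated readings is 2.47 min, and the coupling partner's first half-life by this step alone is 2.11 min.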